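**Plan**

- Feature used: in each half, ring A (C4a, C5, C6, C7, C8, C8a; flavanone numbering, double primes for the 7-methoxy half) has the chelated 5-OH next to C4a and an oxygen at C7. A vinylketene C4a=C8a–C8H=C5=O and an alkoxyacetylene C6≡C7–O assemble exactly this 1,3-dioxygenated benzene.
- Retrosynthesis: remove the 7''-O-methyl (the 7,7''-diol is C2-symmetric), then cut both rings A at C8–C8a, C5–C6, C7–C8 and C4a–C5 back to a 3,3'-bi(6-diazoacetyl-2,3-dihydropyran-4-one). Each pyranone is cut at O1–C8a (β-hydroxy ynone) and C4–C4a (acetylide plus γ-lactone), then the two benzylic C2–O bonds, and last C3–C3''.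
- Forward: C3–C3'' by oxidative homocoupling of an acyl oxazolidinone enolate; a cis-fused bislactone by double benzylic oxidation; both rings C by acetylide opening and 6-endo cyclisation; side chains adjusted to diazoketones; both rings A in one double benzannulation; debenzylation; one O-methylation.
- Stereochemistry: C3 and C3'' come from the (S)-valine-derived auxiliary in the homocoupling. C2 and C2'' are set by substrate control when each lactone closes with its aryl group on the convex face; this becomes the cis 2,3-relationship (2S,3S,2''S,3''S) of both pyranones. No stereocentre is formed afterwards.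

Key step: step 11

Remark: lithium and potassium salts formed by simple deprotonation of a numbered compound (enolates, acetylides, the N-lithio oxazolidinone, potassium benzyl oxide) are treated as the reactive form of that compound and keep its number.

**Route**

Step 1
Reactants: 1 (S)-4-isopropyl-1,3-oxazolidin-2-one; 2 3-(4-methoxyphenyl)propanoyl chloride
Product: 3 (S)-4-isopropyl-3-[3-(4-methoxyphenyl)propanoyl]-1,3-oxazolidin-2-one
Conditions: n-BuLi, THF, −78 °C; then 2, −78 → 0 °C
Reagents that add atoms: none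
Why: N-acylation of the lithiated oxazolidinone by an acid chloride is the standard imide formation; no stereocentre is formed and the (S) centre of the auxiliary is untouched.

Step 2
Reactants: 3 (S)-4-isopropyl-3-[3-(4-methoxyphenyl)propanoyl]-1,3-oxazolidin-2-one (two molecules)
Product: 4 (2R,3R)-1,4-bis[(S)-4-isopropyl-2-oxo-1,3-oxazolidin-3-yl]-2,3-bis(4-methoxybenzyl)butane-1,4-dione
Conditions: LiN(iPr)2 (1.1 equiv), THF, −78 °C; TiCl4 (1.1 equiv), −78 °C → rt
Reagents that add atoms: none
Why: Oxidative enolate homocoupling (TiCl4 as one-electron oxidant) of the chelated Z-enolate, a reaction established for 3-arylpropanoyl oxazolidinones; each enolate reacts on the face opposite the isopropyl group, the same facial sense as an auxiliary-controlled alkylation, which should give the C2-symmetric (2R,3R) dimer that carries C3 and C3'' of the target.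

Step 3
Reactants: 4 (2R,3R)-1,4-bis[(S)-4-isopropyl-2-oxo-1,3-oxazolidin-3-yl]-2,3-bis(4-methoxybenzyl)butane-1,4-dione
Product: 6 (2R,3R)-2,3-bis(4-methoxybenzyl)succinic acid, via bis(peroxy acid) 5 (not isolated)
Conditions: LiOH, H2O2, THF–H2O, 0 °C; Na2SO3; then HCl to pH 2
Reagents that add atoms: hydrogen peroxide (as lithium hydroperoxide), OO
Why: Hydroperoxide cleavage of N-acyl oxazolidinones attacks the exocyclic carbonyl without α-epimerisation and returns the auxiliary, and sulfite reduces the peroxy acid to the acid.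

Step 4
Reactants: 6 (2R,3R)-2,3-bis(4-methoxybenzyl)succinic acid
Product: 8 (3S,3aS,6S,6aS)-3,6-bis(4-methoxyphenyl)tetrahydro-1H,3H-furo[3,4-c]furan-1,4-dione (cis-fused bislactone with both aryl groups exo), via lactone acid 7 (not isolated)
Conditions: DDQ (2.5 equiv), AcOH, 70 °C
Reagents that add atoms: none
Why: DDQ benzylic oxidative lactonisation (hydride abstraction from each 4-methoxybenzylic CH2, capture of the cation by the γ-carboxylic acid); each new benzylic centre is set with aryl trans to the neighbouring ring substituent, that is on the convex face of the bicycle, which is both the kinetic mode of closure and the thermodynamic isomer because the 4-methoxybenzylic C–O bond can re-ionise, while the bridgeheads are locked by the cis ring fusion.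

Step 5
Reactants: 8 the exo,exo-bislactone; 9 2-methylbut-1-en-3-yne (2.6 equiv)
Product: 11 (6S,7S)-6,7-bis[(S)-hydroxy(4-methoxyphenyl)methyl]-2,11-dimethyldodeca-1,11-diene-3,9-diyne-5,8-dione, via bis(lactol) 10 (not isolated)
Conditions: 9, n-BuLi, THF, −78 °C; then 8, −78 °C; AcOH, −78 °C
Reagents that add atoms: none
Why: Addition of a lithium acetylide to a γ-lactone stops at the lactolate, which is stable at −78 °C, and gives the hydroxy ynone on protonation (C4–C4a and C4''–C4a'' formed); no stereocentre is touched, and the low temperature and cold acidic quench avoid bridgehead enolisation and retro-aldol cleavage.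

Step 6
Reactants: 11 the bis(β-hydroxy ynone)
Product: 12 (2S,2'S,3S,3'S)-2,2'-bis(4-methoxyphenyl)-6,6'-di(prop-1-en-2-yl)-2,2',3,3'-tetrahydro-4H,4'H-[3,3'-bipyran]-4,4'-dione
Conditions: Ph3PAuCl (5 mol%), AgOSO2CF3 (5 mol%), CH2Cl2, rt
Reagents that add atoms: none
Why: Gold-catalysed 6-endo-dig hydroalkoxylation (intramolecular oxa-Michael addition) of β-hydroxy ynones is a standard entry to 2,3-dihydro-4H-pyran-4-ones; each benzylic hydroxyl reaches only the distal alkyne carbon of its own ynone, hemiketal formation with the other carbonyl is reversible and has no dehydration path, and the syn relationship set in step 4 appears unchanged as the cis 2,3-relationship.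

Step 7
Reactants: 12 the bis(6-isopropenyl pyranone)
Product: 14 (2S,2'S,3S,3'S)-6,6'-diacetyl-2,2'-bis(4-methoxyphenyl)-2,2',3,3'-tetrahydro-4H,4'H-[3,3'-bipyran]-4,4'-dione, via bis(diol) 13 (not isolated)
Conditions: OsO4 (2 mol%), NaIO4 (4.5 equiv), 2,6-lutidine, dioxane–H2O, rt
Reagents that add atoms: osmium tetroxide, O=[Os](=O)(=O)=O; sodium periodate, [Na+].[O-]I(=O)(=O)=O
Why: Lemieux–Johnson cleavage should take the electron-richer terminal 1,1-disubstituted alkene in preference to the carbonyl-deactivated ring enol ether double bond and the anisyl rings, and the buffered medium leaves C3 and C3' alone.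

Step 8
Reactants: 14 the bis(6-acetyl pyranone)
Product: 16 (2S,2'S,3S,3'S)-6,6'-bis(2-diazoacetyl)-2,2'-bis(4-methoxyphenyl)-2,2',3,3'-tetrahydro-4H,4'H-[3,3'-bipyran]-4,4'-dione, via bis(trifluoroacetyl ketone) 15 (not isolated)
Conditions: LiN(SiMe3)2 (2.3 equiv), THF, −78 °C; CF3CO2CH2CF3, −78 °C; 5% HCl work-up; then MsN3, Et3N, H2O, MeCN, rt
Reagents that add atoms: methanesulfonyl azide, CS(=O)(=O)N=[N+]=[N-]
Why: Detrifluoroacetylative diazo transfer (kinetic deprotonation of the unhindered acetyl CH3, Claisen trapping as the trifluoroacetyl ketone, diazo transfer with loss of the trifluoroacetyl group) is the standard route to α'-diazo-α,β-unsaturated ketones, and the hindered tertiary C3 and C3' hydrogens should not be removed at −78 °C.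

Step 9
Reactants: 17 benzyl alcohol; 18 trichloroethylene
Product: 20 benzyl (E)-1,2-dichlorovinyl ether, via dichloroacetylene 19 (not isolated)
Conditions: KH, THF, 0 °C; then 18, 0 °C → rt
Reagents that add atoms: none
Why: The trichloroethylene route to 1,2-dichlorovinyl ethers: the alkoxide dehydrochlorinates trichloroethylene and adds anti to the dichloroacetylene so formed, giving the E ether.

Step 10
Reactants: 20 benzyl (E)-1,2-dichlorovinyl ether
Product: 22 benzyl ethynyl ether (benzyloxyacetylene), via benzyl chloroethynyl ether 21 (not isolated)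
Conditions: n-BuLi (2.3 equiv), Et2O, −78 → −40 °C; MeOH, −78 °C; kept cold and used promptly
Reagents that add atoms: none
Why: Elimination of HCl to the chloroalkyne, chlorine–lithium exchange and protonation of the lithium alkoxyacetylide is the usual ynol ether synthesis, and the cold work-up stays below the temperature at which benzyl alkynyl ethers undergo [3,3] rearrangement.

Step 11
Reactants: 16 the bis(diazoketone); 22 benzyl ethynyl ether (3 equiv)
Product: 27 (2S,2''S,3S,3''S)-7,7''-bis(benzyloxy)-5,5''-dihydroxy-4',4'''-dimethoxy-3,3''-biflavanone, via bis(vinylketene) 23 (not isolated), via bis(cyclobutenone) 24 (not isolated), via bis(dienylketene) 25 (not isolated), via bis(cyclohexadienone) 26 (not isolated)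
Conditions: 22, hν (365 nm), ClCH2CH2Cl, 20 °C; excess 22 removed in vacuo; PhMe, 80 °C
Reagents that add atoms: none
Why: Irradiation expels N2 from each diazoketone and the pyranone carbon C8a migrates to the carbene carbon (Wolff rearrangement), giving a vinylketene whose ketene carbon becomes C5 and whose vinyl group is the endocyclic C4a=C8a bond. The electron-rich CH terminus of benzyloxyacetylene attacks the electrophilic ketene carbon in a regiospecific [2+2] cycloaddition (C5–C6 and C7–C8), so the 3-benzyloxy-4-vinylcyclobutenone carries oxygen at the future C7; this polarity match fixes the free hydroxyl at C5 beside C4a and the ether at C7. Heating opens each cyclobutenone by 4π electrocyclic cleavage to a dienylketene, which closes ring A by thermal 6π electrocyclisation (C4a–C5) and tautomerises to the chelated phenol; this is the Danheiser benzannulation in its photochemical diazoketone form, known with alkoxy- and silyloxyalkynes. Two benzene rings and eight skeletal bonds are formed and no stereocentre is created. The step needs chemoselective ketene capture and retention of the four existing centres: the alkyne is in excess while the ketene is generated at room temperature, the phenol appears only in the thermal stage when no ketene source remains (so aryl ester formation is avoided), and the medium is neutral and aprotic, so the epimerisable C3 and C3'' hydrogens α to the ketones meet neither acid nor base.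

Step 12
Reactants: 27 the 7,7''-bis(benzyl ether)
Product: 28 (2S,2''S,3S,3''S)-5,5'',7,7''-tetrahydroxy-4',4'''-dimethoxy-3,3''-biflavanone
Conditions: H2 (1 atm), 10% Pd/C, EtOAc, rt
Reagents that add atoms: none
Why: Hydrogenolysis of aryl benzyl ethers over Pd/C is neutral and routine for benzyloxyflavanones; the chelated aryl ketones, the C2–O1 bonds and the stereocentres should survive.

Step 13
Reactants: 28 the C2-symmetric tetraphenol
Product: 29 (2S,2''S,3S,3''S)-5,5'',7-trihydroxy-7'',4',4'''-trimethoxy-3,3''-biflavanone (target, CNP0184936.4)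
Conditions: CH2N2 (1.0 equiv), Et2O–MeOH, 0 °C; recovered 28 recycled
Reagents that add atoms: diazomethane, C=[N+]=[N-]
Why: Diazomethane O-methylates the acidic free 7-hydroxyl but not the 5-hydroxyl hydrogen-bonded to C4=O (classical selective 7-O-methylation of flavanones) under neutral conditions; the two 7-hydroxyls are homotopic, so one equivalent should give the single monomethyl ether in a statistical mixture with recoverable 28 and the dimethyl ether.

**Compound list**

1 | (S)-4-isopropyl-1,3-oxazolidin-2-one | CC(C)[C@H]1COC(=O)N1 | starting material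
2 | 3-(4-methoxyphenyl)propanoyl chloride | COc1ccc(CCC(Cl)=O)cc1 | starting material
3 | (S)-4-isopropyl-3-[3-(4-methoxyphenyl)propanoyl]-1,3-oxazolidin-2-one | COc1ccc(CCC(=O)N2C(=O)OC[C@@H]2C(C)C)cc1 | intermediate
4 | (2R,3R)-1,4-bis[(S)-4-isopropyl-2-oxo-1,3-oxazolidin-3-yl]-2,3-bis(4-methoxybenzyl)butane-1,4-dione | COc1ccc(C[C@@H](C(=O)N2C(=O)OC[C@@H]2C(C)C)[C@H](C(=O)N2C(=O)OC[C@@H]2C(C)C)Cc2ccc(OC)cc2)cc1 | intermediate
5 | (2R,3R)-2,3-bis(4-methoxybenzyl)butanediperoxoic acid (bis(peroxy acid)) | COc1ccc(C[C@@H](C(=O)OO)[C@H](C(=O)OO)Cc2ccc(OC)cc2)cc1 | intermediate (not isolated)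
6 | (2R,3R)-2,3-bis(4-methoxybenzyl)succinic acid | COc1ccc(C[C@@H](C(O)=O)[C@H](C(O)=O)Cc2ccc(OC)cc2)cc1 | intermediate
7 | (2S,3S,4R)-4-(4-methoxybenzyl)-2-(4-methoxyphenyl)-5-oxotetrahydrofuran-3-carboxylic acid (lactone acid) | COc1ccc([C@H]2OC(=O)[C@H](Cc3ccc(OC)cc3)[C@@H]2C(O)=O)cc1 | intermediate (not isolated)
8 | (3S,3aS,6S,6aS)-3,6-bis(4-methoxyphenyl)tetrahydro-1H,3H-furo[3,4-c]furan-1,4-dione (cis-fused, both aryl groups exo) | COc1ccc([C@H]2OC(=O)[C@H]3[C@@H]2C(=O)O[C@@H]3c2ccc(OC)cc2)cc1 | intermediate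
9 | 2-methylbut-1-en-3-yne | C=C(C)C#C | starting material
10 | (3S,3aS,6S,6aS)-3,6-bis(4-methoxyphenyl)-1,4-bis(3-methylbut-3-en-1-yn-1-yl)tetrahydro-1H,3H-furo[3,4-c]furan-1,4-diol (bis(lactol), anomeric centres undefined) | COc1ccc([C@H]2OC(O)(C#CC(C)=C)[C@H]3[C@@H]2C(O)(C#CC(C)=C)O[C@@H]3c2ccc(OC)cc2)cc1 | intermediate (not isolated)
11 | (6S,7S)-6,7-bis[(S)-hydroxy(4-methoxyphenyl)methyl]-2,11-dimethyldodeca-1,11-diene-3,9-diyne-5,8-dione | COc1ccc([C@@H](O)[C@@H](C(=O)C#CC(C)=C)[C@H](C(=O)C#CC(C)=C)[C@H](O)c2ccc(OC)cc2)cc1 | intermediate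
12 | (2S,2'S,3S,3'S)-2,2'-bis(4-methoxyphenyl)-6,6'-di(prop-1-en-2-yl)-2,2',3,3'-tetrahydro-4H,4'H-[3,3'-bipyran]-4,4'-dione | COc1ccc([C@H]2OC(C(C)=C)=CC(=O)[C@H]2[C@@H]2C(=O)C=C(C(C)=C)O[C@@H]2c2ccc(OC)cc2)cc1 | intermediate
13 | (2S,2'S,3S,3'S)-6,6'-bis(1,2-dihydroxypropan-2-yl)-2,2'-bis(4-methoxyphenyl)-2,2',3,3'-tetrahydro-4H,4'H-[3,3'-bipyran]-4,4'-dione (bis(diol), carbinol centres undefined) | COc1ccc([C@H]2OC(C(C)(O)CO)=CC(=O)[C@H]2[C@@H]2C(=O)C=C(C(C)(O)CO)O[C@@H]2c2ccc(OC)cc2)cc1 | intermediate (not isolated)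
14 | (2S,2'S,3S,3'S)-6,6'-diacetyl-2,2'-bis(4-methoxyphenyl)-2,2',3,3'-tetrahydro-4H,4'H-[3,3'-bipyran]-4,4'-dione | COc1ccc([C@H]2OC(C(C)=O)=CC(=O)[C@H]2[C@@H]2C(=O)C=C(C(C)=O)O[C@@H]2c2ccc(OC)cc2)cc1 | intermediate
15 | (2S,2'S,3S,3'S)-2,2'-bis(4-methoxyphenyl)-6,6'-bis(4,4,4-trifluoro-3-oxobutanoyl)-2,2',3,3'-tetrahydro-4H,4'H-[3,3'-bipyran]-4,4'-dione | COc1ccc([C@H]2OC(C(=O)CC(=O)C(F)(F)F)=CC(=O)[C@H]2[C@@H]2C(=O)C=C(C(=O)CC(=O)C(F)(F)F)O[C@@H]2c2ccc(OC)cc2)cc1 | intermediate (not isolated)
16 | (2S,2'S,3S,3'S)-6,6'-bis(2-diazoacetyl)-2,2'-bis(4-methoxyphenyl)-2,2',3,3'-tetrahydro-4H,4'H-[3,3'-bipyran]-4,4'-dione | COc1ccc([C@H]2OC(C(=O)C=[N+]=[N-])=CC(=O)[C@H]2[C@@H]2C(=O)C=C(C(=O)C=[N+]=[N-])O[C@@H]2c2ccc(OC)cc2)cc1 | intermediate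
17 | benzyl alcohol | OCc1ccccc1 | starting material
18 | trichloroethylene | ClC=C(Cl)Cl | starting material
19 | dichloroacetylene | ClC#CCl | intermediate (not isolated)
20 | benzyl (E)-1,2-dichlorovinyl ether | Cl/C=C(/Cl)OCc1ccccc1 | intermediate
21 | benzyl chloroethynyl ether | ClC#COCc1ccccc1 | intermediate (not isolated)
22 | benzyl ethynyl ether (benzyloxyacetylene) | C#COCc1ccccc1 | intermediate
23 | (2S,2'S,3S,3'S)-2,2'-bis(4-methoxyphenyl)-6,6'-bis(2-oxoethenyl)-2,2',3,3'-tetrahydro-4H,4'H-[3,3'-bipyran]-4,4'-dione (bis(vinylketene)) | COc1ccc([C@H]2OC(C=C=O)=CC(=O)[C@H]2[C@@H]2C(=O)C=C(C=C=O)O[C@@H]2c2ccc(OC)cc2)cc1 | intermediate (not isolated)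
24 | (2S,2'S,3S,3'S)-6,6'-bis[2-(benzyloxy)-4-oxocyclobut-2-en-1-yl]-2,2'-bis(4-methoxyphenyl)-2,2',3,3'-tetrahydro-4H,4'H-[3,3'-bipyran]-4,4'-dione (bis(cyclobutenone), cyclobutenyl centres undefined) | COc1ccc([C@H]2OC(C3C(=O)C=C3OCc3ccccc3)=CC(=O)[C@H]2[C@@H]2C(=O)C=C(C3C(=O)C=C3OCc3ccccc3)O[C@@H]2c2ccc(OC)cc2)cc1 | intermediate (not isolated)
25 | (2S,2'S,3S,3'S)-6,6'-bis[2-(benzyloxy)-4-oxobuta-1,3-dien-1-yl]-2,2'-bis(4-methoxyphenyl)-2,2',3,3'-tetrahydro-4H,4'H-[3,3'-bipyran]-4,4'-dione (bis(dienylketene)) | COc1ccc([C@H]2OC(C=C(OCc3ccccc3)C=C=O)=CC(=O)[C@H]2[C@@H]2C(=O)C=C(C=C(OCc3ccccc3)C=C=O)O[C@@H]2c2ccc(OC)cc2)cc1 | intermediate (not isolated)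
26 | 4a,4a''-dihydro keto tautomer of 27: (2S,2''S,3S,3''S)-7,7''-bis(benzyloxy)-2,2''-bis(4-methoxyphenyl)-2,3,2'',3''-tetrahydro-3,3''-bichromene-4,5,4'',5''(4aH,4a''H)-tetrone (bis(cyclohexadienone), C4a centres undefined) | COc1ccc([C@H]2OC3=CC(OCc4ccccc4)=CC(=O)C3C(=O)[C@H]2[C@@H]2C(=O)C3C(=O)C=C(OCc4ccccc4)C=C3O[C@@H]2c2ccc(OC)cc2)cc1 | intermediate (not isolated)
27 | (2S,2''S,3S,3''S)-7,7''-bis(benzyloxy)-5,5''-dihydroxy-4',4'''-dimethoxy-3,3''-biflavanone | COc1ccc([C@H]2Oc3cc(OCc4ccccc4)cc(O)c3C(=O)[C@H]2[C@@H]2C(=O)c3c(O)cc(OCc4ccccc4)cc3O[C@@H]2c2ccc(OC)cc2)cc1 | intermediate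
28 | (2S,2''S,3S,3''S)-5,5'',7,7''-tetrahydroxy-4',4'''-dimethoxy-3,3''-biflavanone | COc1ccc([C@H]2Oc3cc(O)cc(O)c3C(=O)[C@H]2[C@@H]2C(=O)c3c(O)cc(O)cc3O[C@@H]2c2ccc(OC)cc2)cc1 | intermediate
29 | (2S,2''S,3S,3''S)-5,5'',7-trihydroxy-7'',4',4'''-trimethoxy-3,3''-biflavanone (CNP0184936.4) | COc1ccc([C@H]2Oc3cc(O)cc(O)c3C(=O)[C@H]2[C@@H]2C(=O)c3c(O)cc(OC)cc3O[C@@H]2c2ccc(OC)cc2)cc1 | target

**Step count and risks**

Total steps: 13. Longest linear sequence: 11 (steps 1 to 8 and 11 to 13); steps 9 and 10 form the two-step side branch to the alkyne.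

Three steps most likely to fail:

Step 11, the double photochemical benzannulation. The photogenerated ketenes may dimerise or be intercepted by adventitious nucleophiles faster than they add to the alkyne, or the enone chromophores may undergo competing photoreactions, so that one or both rings A fail to form. The fallback generates the same vinylketenes thermally. It sets out from 16: a Wolff rearrangement run in water-containing medium (AgO2CPh cat., Et3N, THF–H2O, rt) should give the bis(pyranylacetic acid) F1, and oxalyl chloride with a trace of DMF in CH2Cl2 converts it into the bis(acid chloride) F2. Slow addition of Et3N to F2 and 22 in CH2Cl2 at room temperature dehydrochlorinates each acyl chloride to the vinylketene, which is captured by [2+2] addition as the bis(cyclobutenone) 24. Heating 24 in toluene at 80 °C then completes ring opening and 6π closure, and the fallback comes back to the route at 27.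

Step 4, the double oxidative lactonisation. Hydride abstraction from the mono-methoxylated benzylic positions may be slow, or the benzylic cation may lose a proton to a 4-methoxybenzylidene acid before the carboxyl group captures it, leaving alkene or singly cyclised material. The fallback separates C–H activation from C–O bond formation. It sets out from 6: Wohl–Ziegler bromination (N-bromosuccinimide, cat. (PhCO2)2, PhCF3, 80 °C) should give the bis(benzylic bromide) F3. NaHCO3 in DMF at room temperature then lets each γ-carboxylate displace its 4-methoxybenzylic bromide by an ionising pathway that again places aryl on the convex face, and the fallback comes back to the route at 8.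

Step 8, the diazo transfer. LiN(SiMe3)2 may remove the C3 or C3' hydrogen in competition with the acetyl CH3, which would epimerise the cis 2,3-relationship or open the ring by β-elimination of O1. The fallback keeps strong base away from the pyranones and sets out from 8, replacing steps 5 to 8. Lithium tert-butyl propiolate (tert-butyl propiolate, LiN(iPr)2, THF, −78 °C) opens both lactones to the bis(hydroxy ynone ester) F4. The Ph3PAuCl/AgOSO2CF3 cyclisation of step 6 should then give the bis(pyranone tert-butyl ester) F5, with the ketone directing the hydroxyl to the alkyne carbon that bears the ester. CF3CO2H in CH2Cl2 frees the bis(carboxylic acid) F6, oxalyl chloride with a trace of DMF gives the bis(acid chloride) F7, and excess CH2N2 in Et2O at 0 °C acylates diazomethane (first stage of an Arndt–Eistert sequence), so the fallback comes back to the route at 16.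

**Further compounds**

F1 | step 11 | 2,2'-[(2S,2'S,3S,3'S)-2,2'-bis(4-methoxyphenyl)-4,4'-dioxo-3,3',4,4'-tetrahydro-2H,2'H-[3,3'-bipyran]-6,6'-diyl]diacetic acid | COc1ccc([C@H]2OC(CC(O)=O)=CC(=O)[C@H]2[C@@H]2C(=O)C=C(CC(O)=O)O[C@@H]2c2ccc(OC)cc2)cc1
F2 | step 11 | 2,2'-[(2S,2'S,3S,3'S)-2,2'-bis(4-methoxyphenyl)-4,4'-dioxo-3,3',4,4'-tetrahydro-2H,2'H-[3,3'-bipyran]-6,6'-diyl]diacetyl dichloride | COc1ccc([C@H]2OC(CC(Cl)=O)=CC(=O)[C@H]2[C@@H]2C(=O)C=C(CC(Cl)=O)O[C@@H]2c2ccc(OC)cc2)cc1
F3 | step 4 | (2R,3R)-2,3-bis[bromo(4-methoxyphenyl)methyl]succinic acid (benzylic centres undefined) | COc1ccc(C(Br)[C@@H](C(O)=O)[C@H](C(O)=O)C(Br)c2ccc(OC)cc2)cc1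
F4 | step 8 | di-tert-butyl (5S,6S)-5,6-bis[(S)-hydroxy(4-methoxyphenyl)methyl]-4,7-dioxodeca-2,8-diynedioate | COc1ccc([C@@H](O)[C@@H](C(=O)C#CC(=O)OC(C)(C)C)[C@H](C(=O)C#CC(=O)OC(C)(C)C)[C@H](O)c2ccc(OC)cc2)cc1
F5 | step 8 | di-tert-butyl (2S,2'S,3S,3'S)-2,2'-bis(4-methoxyphenyl)-4,4'-dioxo-3,3',4,4'-tetrahydro-2H,2'H-[3,3'-bipyran]-6,6'-dicarboxylate | COc1ccc([C@H]2OC(C(=O)OC(C)(C)C)=CC(=O)[C@H]2[C@@H]2C(=O)C=C(C(=O)OC(C)(C)C)O[C@@H]2c2ccc(OC)cc2)cc1
F6 | step 8 | (2S,2'S,3S,3'S)-2,2'-bis(4-methoxyphenyl)-4,4'-dioxo-3,3',4,4'-tetrahydro-2H,2'H-[3,3'-bipyran]-6,6'-dicarboxylic acid | COc1ccc([C@H]2OC(C(O)=O)=CC(=O)[C@H]2[C@@H]2C(=O)C=C(C(O)=O)O[C@@H]2c2ccc(OC)cc2)cc1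
F7 | step 8 | (2S,2'S,3S,3'S)-2,2'-bis(4-methoxyphenyl)-4,4'-dioxo-3,3',4,4'-tetrahydro-2H,2'H-[3,3'-bipyran]-6,6'-dicarbonyl dichloride | COc1ccc([C@H]2OC(C(Cl)=O)=CC(=O)[C@H]2[C@@H]2C(=O)C=C(C(Cl)=O)O[C@@H]2c2ccc(OC)cc2)cc1
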